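| setting | violet | ochre | flask |
|---|---|---|---|
| starting complex | 2 mM | 2 mM | 2.0 mM |
| incoming ligand | 1 equiv | 1.5 equiv | 1.00 equiv |
| leaving ligand | 2 equiv | 2 equiv | 2.00 equiv |
| remark | the very flask that is asked about, followed so far | run made earlier |  |
| time |  |  | 2.5 min |

| run | time / s | starting complex / % | complex with four exchanged / % |
|---|---|---|---|
| violet | 10.0 | 86.1 | 0 |
| violet | 15.0 | 81.5 | 0 |
| violet | 20.0 | 76.9 | 0 |
| ochre | 10.0 | 79.5 | 0 |
| ochre | 12.0 | 75.7 | 0 |
| ochre | 20.0 | 64.9 | 0 |
| ochre | 30.0 | 61.2 | 0 |
| ochre | 50.0 | 54.0 | 0 |
| ochre | 60.0 | 50.1 | 0 |
| ochre | 120 | 47.8 | 1.3 |

(scatter of a reading: 1 percentage point)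

- share of the starting complex used up at 2.5 min
- amount of complex with four exchanged if the flask were left three thousand times as long, in percent of the starting complex charged

- candidate steps: complex with two exchanged -> side product A; complex with three exchanged + incoming ligand <-> leaving ligand + complex with four exchanged; complex with two exchanged + incoming ligand <-> leaving ligand + complex with three exchanged; complex with three exchanged -> decomposed reagent; starting complex + incoming ligand <-> leaving ligand + complex with one exchanged; complex with one exchanged + incoming ligand <-> leaving ligand + complex with two exchanged; leaving ligand + complex with four exchanged -> side product B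

What does a starting complex do first? It takes the easy step: it accepts an incoming ligand and gives off a leaving ligand, and then it stands at a fork, since the leaving ligand around it can undo that exchange.

Why suspect the undoing? Because the ochre run lost 20 percentage points of its starting complex by 10.0 s but 2.3 points between 60.0 s and 120 s, which looks like a balance of forward and back traffic.

How is that balance counted? I take 52.2% as reacted in ochre and assume one exchange per reacted complex, which gives 2.82: reacted complex times leaving ligand over starting complex times incoming ligand, the stall quotient, an apparent equilibrium constant.

And the violet flask? The reacted share that returns this quotient with violet's charges is 40.9%, and the asked time is longer than ochre's last reading.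

Where is this weak? The assumption of one exchange per complex is untested, since the runs report starting complex and complex with four exchanged but none of the complexes between them.

The forecast reads the stall as uptake of about 2.5 to 3 incoming ligands per complex, “meaning the later exchanges are fast”, and gives 37% and 0.1%; I stay with 40.9% and have no reckoning of my own for the second question.

The flask gives 40.1% and 0%.

    complex with two exchanged → side product A (k = 0.0130 s⁻¹)
    complex with three exchanged + incoming ligand ⇌ leaving ligand + complex with four exchanged (K = 0.790, k = 8.50 L mol⁻¹ s⁻¹)
    complex with two exchanged + incoming ligand ⇌ leaving ligand + complex with three exchanged (K = 1.90, k = 0.370 L mol⁻¹ s⁻¹)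
    complex with three exchanged → decomposed reagent (k = 0.00530 s⁻¹)
    starting complex + incoming ligand ⇌ leaving ligand + complex with one exchanged (K = 2.40, k = 9.40 L mol⁻¹ s⁻¹)
    complex with one exchanged + incoming ligand ⇌ leaving ligand + complex with two exchanged (K = 1.60, k = 19.0 L mol⁻¹ s⁻¹)
    leaving ligand + complex with four exchanged → side product B (k = 3.00 L mol⁻¹ s⁻¹)

At 2.50 min the flask still holds 43% of its incoming ligand, the first exchange has a backward turnover of 62% of its forward one, and half of its turnover is done by 0.259 min, earlier than the 0.89 min half-life of complex with two exchanged on the path to side product A. My 40.9% stands 0.80 points from the result, although the incoming ligand spent, 57.0% of its charge, exceeds the reacted share, so one exchange per complex was an approximation, and by 25.0 min the flask has used up 45.7%, more than at the asked time, so the stall is a slowing and not a stop.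

With 1.20 equiv of leaving ligand and the rest unchanged, the stall quotient 2.82 gives 47.1%; that neighbour flask computes to 44.5%.

Readings and results come from a simulation on assumed constants, and the scatter is random.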